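## Structural features

The target is an isoflavanquinone: a chroman (benzo ring A fused to dihydropyran ring C; O1, C2, C3, C4, C4a–C8a) that carries at C3 a 2,3-dimethoxy-1,4-benzoquinone (ring B; C1' bonded to C3, carbonyls at C2' and C5', OMe at C3' and C4', H at C6'). C3 is the only stereocentre, (S): a tertiary C–H flanked by the O-bearing C2 methylene, the benzylic C4 methylene and the quinone, with no neighbouring stereocentre and no heteroatom of its own from which it could be set. Ring A carries four contiguous oxygens (O1 on C8a, OMe on C8 and C7, free OH on C6), so it is a mono-etherified 2,3-dimethoxyhydroquinone. Ring B is the oxidised form of the same 5-substituted 2,3-dimethoxy-1,4-dioxygenated benzene. The fragile groups are the quinone (reduction, nucleophiles, and base, which also threatens C3–H through quinone-methide tautomerism) and the p-alkoxyphenol of ring A, whose oxidation would open ring C. The real difficulty is twofold: the C3–C1' bond with its stereocentre between two crowded, oxygen-rich rings, and bringing ring B alone to the quinone level although both rings have the same oxygenation pattern, so an oxidative demethylation could not tell them apart. The feature the key step exploits is that the carbonyl oxygen on C2' lies 1,3 to C4 across the C1'–C3 bond: O(C2')–C2'–C1'–C3–C4 is a latent dihydrofuran ring, so the target is a ring-opened pterocarpan. Ring B can therefore be brought in as the intact quinone, added across the C3=C4 bond of an achiral 2H-chromene (C–C bond at C3, C–O bond at C4), and the C4–O bond cut again reductively.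

## Logic of the disconnections

Numbering: 8 and 7 use isoflavan numbering; 6 uses pterocarpan numbering, with C6a = C3, C11a = C4, C6 = C2, O5 = O1, C6b = C1', C10a = C2', O11 = the oxygen on C2', C8 = C5'.

**8 to 7.** No skeletal bond is cut; the two C=O groups of ring B are taken back to two O–H groups. The reason is that a reductive step delivers ring B at exactly this level. The gain is that the sensitive quinone appears only in the last operation. The demand on the forward step is an oxidant that takes the free hydroquinone of ring B and leaves the p-alkoxyphenol of ring A alone; a mild oxidant in stoichiometric amount meets this, because ring A cannot reach a quinone without breaking the O1–C8a ether.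

**7 to 6.** This is a reconnection. The C4–H bond of 7 is exchanged for a C4–O bond to the oxygen on C2', and the O–H on C6 for O–CH2Ph; in the forward direction one hydrogenolysis cuts C11a–O11 and PhCH2–O of 6. The reason is that the cis-fused dihydrofuran of 6 is the signature of a quinone–alkene annulation. The gain is a rigid tetracycle in which C3 is locked and the two ring-B oxygens are already differentiated (one tied to C4, one free). The demand is that the benzylic C–O bond is cleaved without ionising C11a, since loss of the C6a proton and re-reduction would erode the configuration.

**6 to 5 and 1 (key).** Bonds cut: C6a–C6b (the C3–C1' bond of 8) and C11a–O11. The reason is that both bonds form in one polar [3+2] annulation between the styrene-type C3=C4 bond of 5 and the enone-plus-carbonyl-oxygen unit of 1. The gain is the largest of the route: a 26-carbon tetracycle with two stereocentres falls to two achiral pieces, and ring B arrives with its oxygens in place, so no oxidant ever has to choose between rings A and B. The demand is that a chiral Lewis acid on 1 selects one enantiotopic face of the alkene of 5; regiochemistry is fixed by the substrates (see step 5).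

**5 to 4.** Bond cut: C4–C4a, with the C2–C3–C4 unit returned to an O-propargyl group. The reason is that an aryl propargyl ether gives a 2H-chromene by a thermal sigmatropic cascade with no further reagent. The gain is that ring C comes from a three-carbon electrophile. The demand is a single free ortho position on the arene, which 4 has because the other is blocked by OMe.

**4 to 3, and 3 to 2.** Bonds cut: O–CH2C≡CH, then O–CH2Ph. Both are ether formations on phenols. The benzyl group is chosen because step 6 removes it at no cost. The demand on the second is mono-alkylation of a symmetric diol, handled by using 2 in excess; because 2 is C2-symmetric, either hydroxyl gives the same product.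

**2 to 1.** No skeletal bond is cut; the diol is taken back to the quinone. The gain is that 1 is the single aromatic starting material for both rings A and B. The demand is only a clean two-electron reduction.

## Other disconnections considered

**Alternative 1:** (the first that comes to mind) Cut the C3–H/C4–H pair and the quinone oxidation level. Forward key step: asymmetric hydrogenation (Ir–P,N catalyst) of the isoflav-3-ene A1 to the (S)-isoflavan A2, then oxidative demethylation of the 2,3,4,5-tetramethoxyphenyl ring with Ce(IV) and debenzylation. Grounds for preferring the chosen plan: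
- Ring A of A2 is a 1,2,3,4-tetraalkoxybenzene para-dioxygenated at C6/C8a exactly as ring B is at C2'/C5'. An oxidative demethylation has no structural basis for choosing ring B, and attack on ring A opens ring C.
- A1 is a trisubstituted cyclic styrene bearing an ortho-alkoxy aryl group, a demanding class for enantioselective hydrogenation.
- A1 must be assembled from two separately built pentasubstituted arenes, which roughly doubles the step count.

**Alternative 2:** Cut at the C4 oxidation level and set C3 by a dynamic step. Forward key step: Ru(II)–TsDPEN transfer hydrogenation of the racemic isoflavanone A3 with dynamic kinetic resolution through its enol, funnelling both enantiomers to the cis-(3S,4S)-isoflavan-4-ol A4. Hydrogenolysis of the C4–OH and the three benzyl ethers would reach 7, and the end game would be the same. Grounds for preferring the chosen plan: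
- The stereocontrol is sound, but A3 again needs an aryl-acetyl coupling of two pentasubstituted rings and a ring closure, which makes the route about twice as long.
- The C4 oxygen is introduced only to be removed.
- The key step forms no skeletal bond, whereas step 5 forms the C3–C1' bond and the stereocentre together.

**Alternative 3:** Cut ring B itself (C1'–C2' and C5'–C6' region) and build the quinone de novo. Forward key step: the lithium acetylide of the (3S)-3-ethynylchroman A5 adds to dimethyl squarate to give the 4-alkynyl-4-hydroxycyclobutenone A6; thermolysis (Moore rearrangement: ring opening to an alkynyl-ethenyl ketene, closure to a diradical, hydrogen transfer) gives the 2,3-dimethoxy-5-alkylbenzoquinone, and desilylation gives 8. Grounds for preferring the chosen plan: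
- This avoids any oxidation, but it leaves C3 untouched: the stereocentre of A5 needs a separate asymmetric step.
- The alkyne must come from one-carbon homologation of a C3 aldehyde function that sits β to the aryloxy oxygen, where retro-oxa-Michael opening threatens the configuration.
- The aryl σ-radical of the diradical sits ortho to the chromanyl group and can abstract hydrogen from C2 or C4 through a six-membered transition state.
- The count is about twice that of the chosen route.

Key step: step 5

Assumption on the ligand: the sense of induction of the titanium TADDOLate with this chromene is assumed, not known. The (4R,5R)-ligand is written; if it should favour the (6aR,11aR) series, the (4S,5S)-ligand is used and nothing else changes.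

Assumption on supply: 1 is treated as a catalogue compound.

## Route

Step 1
Reactants: 1 2,3-dimethoxycyclohexa-2,5-diene-1,4-dione
Product: 2 2,3-dimethoxybenzene-1,4-diol
Conditions: H2 (1 atm), 5% Pd/C, EtOAc, rt; filtered under Ar and used at once
Reagents that add atoms: none
Why: Catalytic hydrogenation of a p-quinone stops cleanly at the hydroquinone because the arene formed is inert under these conditions; the product is air-sensitive and is carried on directly.

Step 2
Reactants: 2 2,3-dimethoxybenzene-1,4-diol
Product: 3 4-(benzyloxy)-2,3-dimethoxyphenol
Conditions: 2 (1.5 equiv), BnBr (1.0 equiv), K2CO3, degassed DMF, rt, Ar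
Reagents that add atoms: benzyl bromide, BrCc1ccccc1
Why: Williamson ether synthesis on a C2-symmetric diol, so either hydroxyl gives the same monoether; 2 is used in excess so that the monoether should dominate over the diether, and unchanged 2 is recovered.

Step 3
Reactants: 3 4-(benzyloxy)-2,3-dimethoxyphenol
Product: 4 1-(benzyloxy)-2,3-dimethoxy-4-(prop-2-yn-1-yloxy)benzene
Conditions: propargyl bromide, K2CO3, acetone, reflux
Reagents that add atoms: propargyl bromide, C#CCBr
Why: Williamson ether synthesis of the only free phenol with a primary propargylic halide; no other nucleophilic site is present.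

Step 4
Reactants: 4 1-(benzyloxy)-2,3-dimethoxy-4-(prop-2-yn-1-yloxy)benzene
Product: 5 6-(benzyloxy)-7,8-dimethoxy-2H-chromene
Conditions: PhNEt2, 200 °C, Ar, sealed vessel
Reagents that add atoms: none
Why: Aryl propargyl ether Claisen rearrangement to the ortho-allenyl dienone, enolisation, [1,5]-H shift and oxa-6π electrocyclisation give the 2H-chromene; only one ortho position carries hydrogen (the other bears OMe), so a single regioisomer should form.

Step 5
Reactants: 5 6-(benzyloxy)-7,8-dimethoxy-2H-chromene; 1 2,3-dimethoxycyclohexa-2,5-diene-1,4-dione
Product: 6 (6aS,11aS)-2-(benzyloxy)-3,4,9,10-tetramethoxy-6a,11a-dihydro-6H-[1]benzofuro[3,2-c]chromen-8-ol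
Conditions: (4R,5R)-TADDOL, TiCl4/Ti(OiPr)4 (1:1), CH2Cl2, rt then −78 °C; 1; then 5, −78 → −40 °C; sat. aq. NaHCO3
Reagents that add atoms: none
Why: This is the Ti(IV)-promoted formal [3+2] cycloaddition of a 2-alkoxy-1,4-benzoquinone with a styrene-type alkene (the quinone–chromene route to pterocarpans) in its TADDOLate-mediated enantioselective form. The titanium binds C1=O and the neighbouring OMe of 1 as a five-membered chelate, and the nucleophilic C3 of 5 adds to the unsubstituted C5 of 1, conjugate to the chelated carbonyl, forming C6a–C6b. The resulting C4 cation is benzylic and stabilised by O1 (ortho) and 7-OMe (para); it is captured by the adjacent carbonyl oxygen of the quinone unit in a 5-exo closure onto the cation (ring O11–C11a–C6a–C6b–C10a), and tautomerisation to the phenol makes the sequence irreversible. C6a (C3 of the target) is set in the C–C bond formation by the C2-symmetric titanate, which shields one face of the chelated quinone so that only one enantiotopic face of the C3=C4 bond of 5 can reach C5. C11a is not chosen independently, since the 5/6 fusion can only be cis and oxygen is delivered to the face of C4 on which the quinone already sits; this centre is erased in step 6. Regiochemistry on 1 needs no control because C5 and C6 are homotopic, and on 5 it is fixed by cation stability, as the reverse polarity would put the charge on non-benzylic C3. Capture at oxygen rather than at carbon is favoured by the strongly stabilised cation and by aromatisation. The free 8-OH of 6 marks the ring-B oxygen that was not used, so both ring-B oxygens arrive at the hydroquinone level without any oxidant, and the enantiomeric purity of 6 should be upgradable by recrystallisation at this configurationally locked stage.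

Step 6
Reactants: 6 (6aS,11aS)-2-(benzyloxy)-3,4,9,10-tetramethoxy-6a,11a-dihydro-6H-[1]benzofuro[3,2-c]chromen-8-ol
Product: 8 5-[(3S)-6-hydroxy-7,8-dimethoxy-3,4-dihydro-2H-chromen-3-yl]-2,3-dimethoxycyclohexa-2,5-diene-1,4-dione, via hydroquinone 7 (not isolated)
Conditions: H2 (3 atm), 10% Pd/C, EtOAc–AcOH (20:1), rt; filtered under Ar, evaporated; then Ag2O (1.0 equiv), Na2SO4, Et2O, 0 °C
Reagents that add atoms: none
Why: Catalytic hydrogenolysis cleaves the benzylic C11a–O11 bond (the classical pterocarpan to 2'-hydroxyisoflavan opening) and the benzyl ether, leaving C6a untouched, so (6aS) becomes (3S) with the same spatial arrangement. The stoichiometric mild oxidant then takes the only true hydroquinone (ring B) to the quinone; ring A cannot become a quinone without C–O cleavage, and any ring-A phenoxyl radical would be reduced back by remaining hydroquinone.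

## Compound list

1 | 2,3-dimethoxycyclohexa-2,5-diene-1,4-dione | COC1=C(OC)C(=O)C=CC1=O | starting material
2 | 2,3-dimethoxybenzene-1,4-diol | COc1c(O)ccc(O)c1OC | intermediate
3 | 4-(benzyloxy)-2,3-dimethoxyphenol | COc1c(O)ccc(OCc2ccccc2)c1OC | intermediate
4 | 1-(benzyloxy)-2,3-dimethoxy-4-(prop-2-yn-1-yloxy)benzene | COc1c(OCC#C)ccc(OCc2ccccc2)c1OC | intermediate
5 | 6-(benzyloxy)-7,8-dimethoxy-2H-chromene | COc1c(OCc2ccccc2)cc2C=CCOc2c1OC | intermediate
6 | (6aS,11aS)-2-(benzyloxy)-3,4,9,10-tetramethoxy-6a,11a-dihydro-6H-[1]benzofuro[3,2-c]chromen-8-ol | COc1c(OC)c2O[C@@H]3c4cc(OCc5ccccc5)c(OC)c(OC)c4OC[C@@H]3c2cc1O | intermediate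
7 | 2-[(3S)-6-hydroxy-7,8-dimethoxy-3,4-dihydro-2H-chromen-3-yl]-5,6-dimethoxybenzene-1,4-diol | COc1c(OC)c(O)c([C@H]2COc3c(cc(O)c(OC)c3OC)C2)cc1O | intermediate
8 | 5-[(3S)-6-hydroxy-7,8-dimethoxy-3,4-dihydro-2H-chromen-3-yl]-2,3-dimethoxycyclohexa-2,5-diene-1,4-dione | COC1=C(OC)C(=O)C([C@H]2COc3c(cc(O)c(OC)c3OC)C2)=CC1=O | target

## Step count and least certain steps

Total step count: 6. Longest linear sequence: 6 steps (1 → 2 → 3 → 4 → 5 → 6 → 8); 1 enters twice, in steps 1 and 5.

**Step 5 (key step).** The most likely failure is poor or reversed facial selectivity: the chiral titanate is bound to the quinone, two bonds away from the forming stereocentre, and its sense for this chromene is assumed. Secondary risks are capture of the benzylic cation at carbon instead of oxygen, Lewis-acid ionisation of the newly formed C11a–O bond, and cationic oligomerisation of the electron-rich alkene.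

Fallback, which forms the same two ring bonds in a different order with a catalyst whose facial sense is predictable; it sets out from 3 and comes back at 6:
- Alkylation of 3 with 2-(2-bromoethyl)-1,3-dioxolane (K2CO3, DMF, 70 °C) would give 2-{2-[4-(benzyloxy)-2,3-dimethoxyphenoxy]ethyl}-1,3-dioxolane F1.
- Mild hydrolysis (aq. HCl, THF, rt) would give 3-[4-(benzyloxy)-2,3-dimethoxyphenoxy]propanal F2.
- Enamine-catalysed α-arylation of F2 with 1, using (S)-α,α-bis[3,5-bis(trifluoromethyl)phenyl]prolinol trimethylsilyl ether (10 mol %) in EtOH–H2O at 0 °C, should give (3S)-3-{[4-(benzyloxy)-2,3-dimethoxyphenoxy]methyl}-6,7-dimethoxy-2,3-dihydro-1-benzofuran-2,5-diol F3. The quinone enters the E-enamine on the face opposite the silyloxydiarylmethyl group, which for the (S)-catalyst places the new aryl group as required; the lactol protects the α-centre.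
- BF3·OEt2 (CH2Cl2, −78 °C) would ionise the lactol, and the tethered, strongly activated ring would close C11a–C11b by intramolecular Friedel–Crafts alkylation to give 6, the cis fusion again being enforced.
- The weak points of this sequence are reversible loss of the β-aryloxy group under amine catalysis and dehydration of the lactol to a benzofuran, which is why it is held in reserve.

**Step 6.** The likely failures are:
- acid-assisted ionisation at C11a followed by loss of the C6a proton and unselective re-hydrogenation, which would erode the enantiomeric purity;
- incomplete C–O hydrogenolysis after fast debenzylation;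
- over-oxidation of ring A once the hydroquinone is consumed.

Fallback, setting out from 6 and coming back at 7: dissolving-metal cleavage (Li, NH3/THF, −78 °C, then NH4Cl). This cuts both benzylic C–O bonds by electron transfer, so no cation and no C6a deprotonation is involved; 7 is then oxidised as in step 6. This fallback makes no new compound (F0).

**Step 4.** The likely failures at 200 °C are closure of the allenylphenol intermediate through oxygen in a 5-exo sense (benzofuran formation) and thermal loss of the benzyl group.

Fallback, setting out from 3 and coming back at 5: ortho-formylation of 3 (MgCl2, Et3N, paraformaldehyde, MeCN, reflux; only one ortho position is free) would give 5-(benzyloxy)-2-hydroxy-3,4-dimethoxybenzaldehyde F4. Treatment with vinyltriphenylphosphonium bromide and K2CO3 in DMF (oxa-Michael addition, then intramolecular Wittig reaction) would build the C2–C3=C4 unit and give 5.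

## Further compounds

F1 | step 5 | 2-{2-[4-(benzyloxy)-2,3-dimethoxyphenoxy]ethyl}-1,3-dioxolane | COc1c(OCCC2OCCO2)ccc(OCc2ccccc2)c1OC
F2 | step 5 | 3-[4-(benzyloxy)-2,3-dimethoxyphenoxy]propanal | COc1c(OCCC=O)ccc(OCc2ccccc2)c1OC
F3 | step 5 | (3S)-3-{[4-(benzyloxy)-2,3-dimethoxyphenoxy]methyl}-6,7-dimethoxy-2,3-dihydro-1-benzofuran-2,5-diol (both C2 epimers) | COc1c(OC)c2OC(O)[C@H](COc3ccc(OCc4ccccc4)c(OC)c3OC)c2cc1O
F0 | step 6 | none | none
F4 | step 4 | 5-(benzyloxy)-2-hydroxy-3,4-dimethoxybenzaldehyde | COc1c(OC)c(O)c(C=O)cc1OCc1ccccc1
A1 | alternative 1 | 6-(benzyloxy)-7,8-dimethoxy-3-(2,3,4,5-tetramethoxyphenyl)-2H-chromene | COc1cc(C2=Cc3cc(OCc4ccccc4)c(OC)c(OC)c3OC2)c(OC)c(OC)c1OC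
A2 | alternative 1 | (3S)-6-(benzyloxy)-7,8-dimethoxy-3-(2,3,4,5-tetramethoxyphenyl)-3,4-dihydro-2H-chromene | COc1cc([C@H]2COc3c(cc(OCc4ccccc4)c(OC)c3OC)C2)c(OC)c(OC)c1OC
A3 | alternative 2 | rac-6-(benzyloxy)-3-[2,5-bis(benzyloxy)-3,4-dimethoxyphenyl]-7,8-dimethoxy-2,3-dihydro-4H-chromen-4-one | O=C1c2cc(OCc3ccccc3)c(OC)c(OC)c2OCC1c4cc(OCc5ccccc5)c(OC)c(OC)c4OCc6ccccc6
A4 | alternative 2 | (3S,4S)-6-(benzyloxy)-3-[2,5-bis(benzyloxy)-3,4-dimethoxyphenyl]-7,8-dimethoxy-3,4-dihydro-2H-chromen-4-ol (cis) | O[C@@H]1c2cc(OCc3ccccc3)c(OC)c(OC)c2OC[C@@H]1c4cc(OCc5ccccc5)c(OC)c(OC)c4OCc6ccccc6
A5 | alternative 3 | (3S)-6-[(tert-butyldimethylsilyl)oxy]-3-ethynyl-7,8-dimethoxy-3,4-dihydro-2H-chromene | C#C[C@H]1COc2c(cc(O[Si](C)(C)C(C)(C)C)c(OC)c2OC)C1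
A6 | alternative 3 | 4-({(3S)-6-[(tert-butyldimethylsilyl)oxy]-7,8-dimethoxy-3,4-dihydro-2H-chromen-3-yl}ethynyl)-4-hydroxy-2,3-dimethoxycyclobut-2-en-1-one (both carbinol epimers) | COC1=C(OC)C(O)(C#C[C@H]2COc3c(cc(O[Si](C)(C)C(C)(C)C)c(OC)c3OC)C2)C1=O
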